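## Retrosynthetic overview

1. Target ⇒ ester bond last (Yamaguchi, then global desilylation): core alcohol 16 + silyl-protected (2E,4E,6S,7S)-dienoic acid 29.
2. 16 ⇒ oxidation of the C3–B bond of 15. 15 ⇒ intramolecular Diels–Alder reaction of vinylallenyl ketone 14 (diene C10=C1–C2=C3, dienophile C4=C5), which gives the C8 ketone/C9=C10/C1=C2 dienone directly.
3. 14 ⇒ ynone 13 ⇒ Sonogashira coupling of alkynol 10 with bromovinyl MIDA boronate 11. 10 ⇒ (R,R)-diepoxybutane 3 (D-threitol series), opened once by (Z)-but-2-en-2-yllithium and once by acetylide; its C7 oxygen stereocentre controls C3, C4 and C5.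
4. 29 ⇒ vinylogous HWE on aldehyde 25 ⇒ SN2 opening (inversion) of the cyclic sulfate of (2S,3S)-butane-2,3-diol by a vinyl nucleophile.
5. Ring order: no ring is pre-formed; both carbocycles close together in the single cycloaddition (bonds C3–C4 and C5–C10).

Assumption: core atoms are given eremophilane-type locants (C1=C2, C3 = ester carbinol, C4 and C5 = methyl-bearing carbons, C7 = carbinol, C8 = ketone, C9=C10); building blocks that supply skeletal carbons are numbered as starting materials.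

## Route

Step 1
Reactants: 1 (+)-1,4-di-O-tosyl-2,3-O-isopropylidene-D-threitol
Product: 2 1,4-di-O-tosyl-D-threitol
Conditions: 2 M aq. HCl (cat.), THF, 50 °C
Reagents that add atoms: none
Why: Acid-catalysed acetal hydrolysis frees the trans-diol without touching the two bought stereocentres (D-tartaric acid series).

Step 2
Reactants: 2 1,4-di-O-tosyl-D-threitol
Product: 3 (2R,3R)-1,2:3,4-diepoxybutane
Conditions: powdered KOH, Et2O, 23 °C; distil
Reagents that add atoms: none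
Why: Twofold intramolecular Williamson reaction (3-exo-tet) on the primary tosylates retains the C–O bonds at the stereocentres and gives the C2-symmetric (R,R)-diepoxide.

Step 3
Reactants: 4 (E)-2-bromobut-2-ene (methyl groups cis); 3 (2R,3R)-1,2:3,4-diepoxybutane
Product: 6 (1R,3E)-3-methyl-1-[(2R)-oxiran-2-yl]pent-3-en-1-ol, via (Z)-but-2-en-2-yllithium 5 (not isolated)
Conditions: 4, t-BuLi (2 equiv), Et2O, −78 °C; then 3 (3 equiv, excess recovered), BF3·OEt2, THF, −78 °C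
Reagents that add atoms: none
Why: Halogen–lithium exchange with retention of alkene geometry, then BF3-assisted SN2 opening of a terminal epoxide carbon; the diepoxide is C2-symmetric so either end gives the same product, and the carbinol centre (future C7) is not touched.

Step 4
Reactants: 6 (1R,3E)-3-methyl-1-[(2R)-oxiran-2-yl]pent-3-en-1-ol
Product: 7 tert-butyl(dimethyl){[(1R,3E)-3-methyl-1-[(2R)-oxiran-2-yl]pent-3-en-1-yl]oxy}silane
Conditions: TBSCl, imidazole, DMF, 23 °C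
Reagents that add atoms: tert-butyldimethylsilyl chloride, CC(C)(C)[Si](C)(C)Cl
Why: Silylation blocks the C7 hydroxyl against Payne rearrangement and differentiates it from the C8 hydroxyl formed next.

Step 5
Reactants: 7 tert-butyl(dimethyl){[(1R,3E)-3-methyl-1-[(2R)-oxiran-2-yl]pent-3-en-1-yl]oxy}silane; 8 acetylene
Product: 10 (4R,5R,7E)-5-[(tert-butyldimethylsilyl)oxy]-7-methylnon-7-en-1-yn-4-ol, via lithium acetylide 9 (not isolated)
Conditions: 8, n-BuLi, THF, −78 °C; BF3·OEt2; then 7, −78 °C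
Reagents that add atoms: none
Why: Yamaguchi-type BF3-mediated SN2 opening of the terminal epoxide carbon by the acetylide at −78 °C (no silyl migration) gives the homopropargylic alcohol; the C8 centre comes from the diepoxide and is erased in step 7.

Step 6
Reactants: 10 (4R,5R,7E)-5-[(tert-butyldimethylsilyl)oxy]-7-methylnon-7-en-1-yn-4-ol; 11 (E)-(2-bromovinyl)boronic acid MIDA ester
Product: 12 2-[(1E,6R,7R,9E)-7-[(tert-butyldimethylsilyl)oxy]-6-hydroxy-9-methylundeca-1,9-dien-3-yn-1-yl]-6-methyl-1,3,6,2-dioxazaborocane-4,8-dione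
Conditions: PdCl2(PPh3)2 (5 mol %), CuI (10 mol %), Et3N, THF, 23 °C
Reagents that add atoms: none
Why: Sonogashira coupling retains the E geometry of the alkenyl bromide and leaves the sp3 MIDA boronate, the free alcohol and the silyl ether untouched.

Step 7
Reactants: 12 2-[(1E,6R,7R,9E)-7-[(tert-butyldimethylsilyl)oxy]-6-hydroxy-9-methylundeca-1,9-dien-3-yn-1-yl]-6-methyl-1,3,6,2-dioxazaborocane-4,8-dione
Product: 15 (3R,4aR,5S,6S)-3-[(tert-butyldimethylsilyl)oxy]-4a,5-dimethyl-6-(6-methyl-4,8-dioxo-1,3,6,2-dioxazaborocan-2-yl)-4,4a,5,6-tetrahydronaphthalen-2(3H)-one, via ynone 13 (not isolated), via vinylallenone 14 (not isolated)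
Conditions: Dess–Martin periodinane, CH2Cl2, 0 → 23 °C; filter, concentrate; then Et3N (0.3 equiv), MeCN (0.01 M), 23 → 75 °C
Reagents that add atoms: none
Why: Dess–Martin oxidation gives the β,γ-ynone, Et3N isomerises it to the vinylallenyl ketone, and its intramolecular Diels–Alder reaction closes both rings; the tether from the allene terminus must lie exo, so both alkene methyls are endo and C3–B, C4–Me and C5–Me come out all-cis, while the bought C7 centre keeps its OTBS group equatorial (trans to the C5 methyl) in the favoured transition state of the base-equilibrating allene epimers (Curtin–Hammett).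

Step 8
Reactants: 15 (3R,4aR,5S,6S)-3-[(tert-butyldimethylsilyl)oxy]-4a,5-dimethyl-6-(6-methyl-4,8-dioxo-1,3,6,2-dioxazaborocan-2-yl)-4,4a,5,6-tetrahydronaphthalen-2(3H)-one
Product: 16 (3R,4aR,5R,6S)-3-[(tert-butyldimethylsilyl)oxy]-6-hydroxy-4a,5-dimethyl-4,4a,5,6-tetrahydronaphthalen-2(3H)-one
Conditions: NaBO3·4H2O, THF/H2O (1:1), 0 → 23 °C
Reagents that add atoms: sodium perborate, [Na+].[Na+].O[B-]1(O)OO[B-](O)(O)OO1
Why: Aqueous perborate hydrolyses the MIDA ester and oxidises the allylic C–B bond by 1,2-migration with retention and without allylic shift, so the C3 hydroxyl is cis to both methyls.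

Step 9
Reactants: 17 (2S,3S)-butane-2,3-diol
Product: 19 (4S,5S)-4,5-dimethyl-1,3,2-dioxathiolane 2,2-dioxide, via cyclic sulfite 18 (not isolated)
Conditions: SOCl2, Et3N, CH2Cl2, 0 °C; then RuCl3 (cat.), NaIO4, MeCN/H2O, 0 °C
Reagents that add atoms: thionyl chloride, O=S(Cl)Cl; sodium periodate, [Na+].[O-]I(=O)(=O)=O
Why: Cyclic sulfite formation and Ru-catalysed oxidation (Gao–Sharpless cyclic sulfate synthesis) activate the diol without touching either bought stereocentre.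

Step 10
Reactants: 19 (4S,5S)-4,5-dimethyl-1,3,2-dioxathiolane 2,2-dioxide; 20 vinylmagnesium bromide
Product: 22 (2S,3S)-3-methylpent-4-en-2-ol, via bromomagnesium alkyl sulfate 21 (not isolated)
Conditions: 20, CuI (10 mol %), THF, −40 → 0 °C; then H2SO4 (cat.), H2O (1 equiv), THF, 23 °C
Reagents that add atoms: none
Why: Cu-catalysed SN2 opening of the cyclic sulfate inverts one of the two equivalent carbons and so gives the syn (2S,3S) methyl/hydroxyl pair; acid hydrolysis of the monoalkyl sulfate (S–O cleavage) releases the alcohol.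

Step 11
Reactants: 22 (2S,3S)-3-methylpent-4-en-2-ol
Product: 23 tert-butyl(dimethyl){[(2S,3S)-3-methylpent-4-en-2-yl]oxy}silane
Conditions: TBSCl, imidazole, DMF, 23 °C
Reagents that add atoms: tert-butyldimethylsilyl chloride, CC(C)(C)[Si](C)(C)Cl
Why: Standard silyl protection of the secondary alcohol for the steps up to the ester coupling.

Step 12
Reactants: 23 tert-butyl(dimethyl){[(2S,3S)-3-methylpent-4-en-2-yl]oxy}silane
Product: 25 (2R,3S)-3-[(tert-butyldimethylsilyl)oxy]-2-methylbutanal, via ozonide 24 (not isolated)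
Conditions: O3, CH2Cl2, −78 °C; then PPh3, −78 → 23 °C
Reagents that add atoms: ozone, [O-][O+]=O
Why: Ozonolysis with reductive work-up cleaves the terminal alkene under neutral conditions, so the α-stereocentre is not epimerised.

Step 13
Reactants: 25 (2R,3S)-3-[(tert-butyldimethylsilyl)oxy]-2-methylbutanal; 26 triethyl (E)-4-phosphonocrotonate
Product: 28 ethyl (2E,4E,6S,7S)-7-[(tert-butyldimethylsilyl)oxy]-6-methylocta-2,4-dienoate, via lithiated phosphonate 27 (not isolated)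
Conditions: 26, LiHMDS, THF, −78 °C; then 25, −78 → 0 °C
Reagents that add atoms: none
Why: Vinylogous Horner–Wadsworth–Emmons olefination forms the 4,5-double bond E-selectively and keeps the 2E bond; at −78 °C the stabilised anion does not epimerise the α-methyl aldehyde.

Step 14
Reactants: 28 ethyl (2E,4E,6S,7S)-7-[(tert-butyldimethylsilyl)oxy]-6-methylocta-2,4-dienoate
Product: 29 (2E,4E,6S,7S)-7-[(tert-butyldimethylsilyl)oxy]-6-methylocta-2,4-dienoic acid
Conditions: LiOH, THF/MeOH/H2O, 23 °C; then 1 M HCl to pH 3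
Reagents that add atoms: lithium hydroxide, [Li+].[OH-]
Why: Saponification of the ethyl ester leaves the silyl ether and the diene geometry unchanged.

Step 15
Reactants: 16 (3R,4aR,5R,6S)-3-[(tert-butyldimethylsilyl)oxy]-6-hydroxy-4a,5-dimethyl-4,4a,5,6-tetrahydronaphthalen-2(3H)-one; 29 (2E,4E,6S,7S)-7-[(tert-butyldimethylsilyl)oxy]-6-methylocta-2,4-dienoic acid
Product: 31 (1R,2S,7R,8aR)-7-[(tert-butyldimethylsilyl)oxy]-1,8a-dimethyl-6-oxo-1,2,6,7,8,8a-hexahydronaphthalen-2-yl (2E,4E,6S,7S)-7-[(tert-butyldimethylsilyl)oxy]-6-methylocta-2,4-dienoate, via mixed anhydride 30 (not isolated)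
Conditions: 29, 2,4,6-trichlorobenzoyl chloride, Et3N, THF, 23 °C; then 16, DMAP, toluene, 23 → 40 °C
Reagents that add atoms: none
Why: Yamaguchi esterification acylates the hindered allylic C3 hydroxyl on oxygen, so its configuration is retained.

Step 16
Reactants: 31 (1R,2S,7R,8aR)-7-[(tert-butyldimethylsilyl)oxy]-1,8a-dimethyl-6-oxo-1,2,6,7,8,8a-hexahydronaphthalen-2-yl (2E,4E,6S,7S)-7-[(tert-butyldimethylsilyl)oxy]-6-methylocta-2,4-dienoate
Product: 32 (1R,2S,7R,8aR)-7-hydroxy-1,8a-dimethyl-6-oxo-1,2,6,7,8,8a-hexahydronaphthalen-2-yl (2E,4E,6S,7S)-7-hydroxy-6-methylocta-2,4-dienoate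
Conditions: HF·pyridine, pyridine/THF, 0 → 23 °C
Reagents that add atoms: none
Why: Fluoride-mediated cleavage of both TBS ethers under buffered, non-basic conditions leaves the allylic ester, the dienone and the α-ketol stereocentre intact.

## Compound list

1 | (+)-1,4-di-O-tosyl-2,3-O-isopropylidene-D-threitol, [(4R,5R)-2,2-dimethyl-1,3-dioxolane-4,5-diyl]bis(methylene) bis(4-methylbenzenesulfonate) | Cc1ccc(cc1)S(=O)(=O)OC[C@H]1OC(C)(C)O[C@@H]1COS(=O)(=O)c1ccc(C)cc1 | starting material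
2 | 1,4-di-O-tosyl-D-threitol, (2R,3R)-2,3-dihydroxybutane-1,4-diyl bis(4-methylbenzenesulfonate) | Cc1ccc(cc1)S(=O)(=O)OC[C@@H](O)[C@H](O)COS(=O)(=O)c1ccc(C)cc1 | intermediate
3 | (2R,3R)-1,2:3,4-diepoxybutane | C1O[C@H]1[C@H]1CO1 | intermediate
4 | (E)-2-bromobut-2-ene (methyl groups cis) | C/C=C(\C)Br | starting material
5 | (Z)-but-2-en-2-yllithium | C/C=C(\C)[Li] | intermediate
6 | (1R,3E)-3-methyl-1-[(2R)-oxiran-2-yl]pent-3-en-1-ol | C/C=C(\C)C[C@@H](O)[C@H]1CO1 | intermediate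
7 | tert-butyl(dimethyl){[(1R,3E)-3-methyl-1-[(2R)-oxiran-2-yl]pent-3-en-1-yl]oxy}silane | C/C=C(\C)C[C@@H](O[Si](C)(C)C(C)(C)C)[C@H]1CO1 | intermediate
8 | acetylene | C#C | starting material
9 | lithium acetylide | [Li]C#C | intermediate
10 | (4R,5R,7E)-5-[(tert-butyldimethylsilyl)oxy]-7-methylnon-7-en-1-yn-4-ol | C/C=C(\C)C[C@@H](O[Si](C)(C)C(C)(C)C)[C@H](O)CC#C | intermediate
11 | (E)-(2-bromovinyl)boronic acid MIDA ester, 2-[(E)-2-bromoethenyl]-6-methyl-1,3,6,2-dioxazaborocane-4,8-dione | C[N+]12CC(=O)O[B-]1(/C=C/Br)OC(=O)C2 | starting material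
12 | 2-[(1E,6R,7R,9E)-7-[(tert-butyldimethylsilyl)oxy]-6-hydroxy-9-methylundeca-1,9-dien-3-yn-1-yl]-6-methyl-1,3,6,2-dioxazaborocane-4,8-dione | C/C=C(\C)C[C@@H](O[Si](C)(C)C(C)(C)C)[C@H](O)CC#C/C=C/[B-]12OC(=O)C[N+]1(C)CC(=O)O2 | intermediate
13 | 2-[(1E,7R,9E)-7-[(tert-butyldimethylsilyl)oxy]-9-methyl-6-oxoundeca-1,9-dien-3-yn-1-yl]-6-methyl-1,3,6,2-dioxazaborocane-4,8-dione | C/C=C(\C)C[C@@H](O[Si](C)(C)C(C)(C)C)C(=O)CC#C/C=C/[B-]12OC(=O)C[N+]1(C)CC(=O)O2 | intermediate
14 | 2-[(1E,7R,9E)-7-[(tert-butyldimethylsilyl)oxy]-9-methyl-6-oxoundeca-1,3,4,9-tetraen-1-yl]-6-methyl-1,3,6,2-dioxazaborocane-4,8-dione (both allene configurations, interconverting) | C/C=C(\C)C[C@@H](O[Si](C)(C)C(C)(C)C)C(=O)C=C=C/C=C/[B-]12OC(=O)C[N+]1(C)CC(=O)O2 | intermediate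
15 | (3R,4aR,5S,6S)-3-[(tert-butyldimethylsilyl)oxy]-4a,5-dimethyl-6-(6-methyl-4,8-dioxo-1,3,6,2-dioxazaborocan-2-yl)-4,4a,5,6-tetrahydronaphthalen-2(3H)-one (boron, 5-Me and 4a-Me all cis; 3-OTBS trans to 4a-Me) | C[N+]12CC(=O)O[B-]1([C@H]3C=CC4=CC(=O)[C@H](O[Si](C)(C)C(C)(C)C)C[C@]4(C)[C@H]3C)OC(=O)C2 | intermediate
16 | (3R,4aR,5R,6S)-3-[(tert-butyldimethylsilyl)oxy]-6-hydroxy-4a,5-dimethyl-4,4a,5,6-tetrahydronaphthalen-2(3H)-one | O[C@H]1C=CC2=CC(=O)[C@H](O[Si](C)(C)C(C)(C)C)C[C@]2(C)[C@H]1C | intermediate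
17 | (2S,3S)-butane-2,3-diol | C[C@H](O)[C@H](C)O | starting material
18 | (4S,5S)-4,5-dimethyl-1,3,2-dioxathiolane 2-oxide | C[C@@H]1OS(=O)O[C@H]1C | intermediate
19 | (4S,5S)-4,5-dimethyl-1,3,2-dioxathiolane 2,2-dioxide | C[C@@H]1OS(=O)(=O)O[C@H]1C | intermediate
20 | vinylmagnesium bromide | C=C[Mg]Br | starting material
21 | bromomagnesium (2S,3S)-3-methylpent-4-en-2-yl sulfate | C[C@H](OS(=O)(=O)[O-])[C@@H](C)C=C.[Mg+2].[Br-] | intermediate
22 | (2S,3S)-3-methylpent-4-en-2-ol | C[C@H](O)[C@@H](C)C=C | intermediate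
23 | tert-butyl(dimethyl){[(2S,3S)-3-methylpent-4-en-2-yl]oxy}silane | C[C@H](O[Si](C)(C)C(C)(C)C)[C@@H](C)C=C | intermediate
24 | 3-[(2R,3S)-3-[(tert-butyldimethylsilyl)oxy]butan-2-yl]-1,2,4-trioxolane (epimers at the ring carbon) | C[C@H](O[Si](C)(C)C(C)(C)C)[C@@H](C)C1OOCO1 | intermediate
25 | (2R,3S)-3-[(tert-butyldimethylsilyl)oxy]-2-methylbutanal | C[C@H](O[Si](C)(C)C(C)(C)C)[C@@H](C)C=O | intermediate
26 | triethyl (E)-4-phosphonocrotonate, ethyl (2E)-4-(diethoxyphosphoryl)but-2-enoate | CCOC(=O)/C=C/CP(=O)(OCC)OCC | starting material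
27 | lithium salt of 26 (C4 carbanion) | [Li+].CCOC(=O)/C=C/[CH-]P(=O)(OCC)OCC | intermediate
28 | ethyl (2E,4E,6S,7S)-7-[(tert-butyldimethylsilyl)oxy]-6-methylocta-2,4-dienoate | C[C@H](O[Si](C)(C)C(C)(C)C)[C@@H](C)/C=C/C=C/C(=O)OCC | intermediate
29 | (2E,4E,6S,7S)-7-[(tert-butyldimethylsilyl)oxy]-6-methylocta-2,4-dienoic acid | C[C@H](O[Si](C)(C)C(C)(C)C)[C@@H](C)/C=C/C=C/C(=O)O | intermediate
30 | (2E,4E,6S,7S)-7-[(tert-butyldimethylsilyl)oxy]-6-methylocta-2,4-dienoic 2,4,6-trichlorobenzoic anhydride | C[C@H](O[Si](C)(C)C(C)(C)C)[C@@H](C)/C=C/C=C/C(=O)OC(=O)c1c(Cl)cc(Cl)cc1Cl | intermediate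
31 | (1R,2S,7R,8aR)-7-[(tert-butyldimethylsilyl)oxy]-1,8a-dimethyl-6-oxo-1,2,6,7,8,8a-hexahydronaphthalen-2-yl (2E,4E,6S,7S)-7-[(tert-butyldimethylsilyl)oxy]-6-methylocta-2,4-dienoate | C[C@H](O[Si](C)(C)C(C)(C)C)[C@@H](C)/C=C/C=C/C(=O)O[C@H]1C=CC2=CC(=O)[C@H](O[Si](C)(C)C(C)(C)C)C[C@]2(C)[C@H]1C | intermediate
32 | (1R,2S,7R,8aR)-7-hydroxy-1,8a-dimethyl-6-oxo-1,2,6,7,8,8a-hexahydronaphthalen-2-yl (2E,4E,6S,7S)-7-hydroxy-6-methylocta-2,4-dienoate | C[C@H](O)[C@@H](C)/C=C/C=C/C(=O)O[C@H]1C=CC2=CC(=O)[C@H](O)C[C@]2(C)[C@H]1C | target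

## Step count and risks

Total step count: 16. Longest linear sequence: 10 steps (steps 1–8, 15, 16); the side chain (steps 9–14) is a six-step branch.

Most likely to fail, first: step 7. Three events must occur in one flask: ynone-to-allenone isomerisation, equilibration of the two allene epimers, and a cycloaddition that builds a quaternary centre. Possible failures are allenone oligomerisation, poor diastereoselection if the allene epimers do not equilibrate, and loss of enantiopurity if C7 epimerises before cyclisation. The fallback sets out from 10 and runs the cycloaddition on a conventional diene. Hydrozirconation of 10 (Cp2ZrHCl, 2.2 equiv) and Pd/ZnCl2-mediated coupling with 11 give the (1E,3E)-dienyl MIDA boronate F1. Dess–Martin oxidation gives the dienyl ketone F2. Thermal intramolecular Diels–Alder reaction (toluene, 130 °C, BHT) through the trans-fused transition state gives the octalone F3 (diastereomers separated). α,β-Dehydrogenation of F3 with IBX (DMSO/toluene, 70 °C) introduces the C9=C10 bond and returns to 15.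

Second: step 8. The C–B bond is vinylogously α to the dienone, so protodeboronation or nucleophilic epoxidation of the dienone can compete with the oxidation. The fallback sets out from 7 and carries oxygen, not boron, through the cycloaddition. Sodium malonaldehyde and 4-methoxybenzyl chloride give (2E)-3-[(4-methoxybenzyl)oxy]prop-2-enal F4, which Colvin homologation (TMSCHN2, LDA) converts into (E)-1-[(4-methoxybenzyl)oxy]but-1-en-3-yne F5. F5 is deprotonated with n-BuLi and opens epoxide 7 (BF3·OEt2, −78 °C) to give the enynol F6. Dess–Martin oxidation gives the ynone F7; Et3N in warm MeCN takes it through the vinylallenone F8 to the cycloadduct PMB ether F9. DDQ (CH2Cl2, pH 7 buffer) removes the PMB group and returns to 16.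

Third: step 15. The alcohol is hindered, and DMAP-activated dienoic acids can isomerise through vinylketenes. The fallback sets out from 16 and builds the diene after the ester bond. Saponification of 26 gives (2E)-4-(diethoxyphosphoryl)but-2-enoic acid F10. DCC/DMAP coupling of this small acid with 16 gives the phosphonate ester F11. Horner–Wadsworth–Emmons reaction of F11 with aldehyde 25 (LiCl, DBU, MeCN, or LiHMDS at −78 °C) returns to 31.

## Further compounds

F1 | step 7 | 2-[(1E,3E,6R,7R,9E)-7-[(tert-butyldimethylsilyl)oxy]-6-hydroxy-9-methylundeca-1,3,9-trien-1-yl]-6-methyl-1,3,6,2-dioxazaborocane-4,8-dione | C/C=C(\C)C[C@@H](O[Si](C)(C)C(C)(C)C)[C@H](O)C/C=C/C=C/[B-]12OC(=O)C[N+]1(C)CC(=O)O2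
F2 | step 7 | 2-[(1E,3E,7R,9E)-7-[(tert-butyldimethylsilyl)oxy]-9-methyl-6-oxoundeca-1,3,9-trien-1-yl]-6-methyl-1,3,6,2-dioxazaborocane-4,8-dione | C/C=C(\C)C[C@@H](O[Si](C)(C)C(C)(C)C)C(=O)C/C=C/C=C/[B-]12OC(=O)C[N+]1(C)CC(=O)O2
F3 | step 7 | (3R,4aR,5S,6S,8aR)-3-[(tert-butyldimethylsilyl)oxy]-4a,5-dimethyl-6-(6-methyl-4,8-dioxo-1,3,6,2-dioxazaborocan-2-yl)-3,4,4a,5,6,8a-hexahydronaphthalen-2(1H)-one | C[N+]12CC(=O)O[B-]1([C@H]3C=C[C@H]4CC(=O)[C@H](O[Si](C)(C)C(C)(C)C)C[C@]4(C)[C@H]3C)OC(=O)C2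
F4 | step 8 | (2E)-3-[(4-methoxybenzyl)oxy]prop-2-enal | COc1ccc(CO/C=C/C=O)cc1
F5 | step 8 | (E)-1-[(4-methoxybenzyl)oxy]but-1-en-3-yne | COc1ccc(CO/C=C/C#C)cc1
F6 | step 8 | (1E,6R,7R,9E)-7-[(tert-butyldimethylsilyl)oxy]-1-[(4-methoxybenzyl)oxy]-9-methylundeca-1,9-dien-3-yn-6-ol | C/C=C(\C)C[C@@H](O[Si](C)(C)C(C)(C)C)[C@H](O)CC#C/C=C/OCc1ccc(OC)cc1
F7 | step 8 | (1E,7R,9E)-7-[(tert-butyldimethylsilyl)oxy]-1-[(4-methoxybenzyl)oxy]-9-methylundeca-1,9-dien-3-yn-6-one | C/C=C(\C)C[C@@H](O[Si](C)(C)C(C)(C)C)C(=O)CC#C/C=C/OCc1ccc(OC)cc1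
F8 | step 8 | (1E,7R,9E)-7-[(tert-butyldimethylsilyl)oxy]-1-[(4-methoxybenzyl)oxy]-9-methylundeca-1,3,4,9-tetraen-6-one | C/C=C(\C)C[C@@H](O[Si](C)(C)C(C)(C)C)C(=O)C=C=C/C=C/OCc1ccc(OC)cc1
F9 | step 8 | (3R,4aR,5R,6S)-3-[(tert-butyldimethylsilyl)oxy]-6-[(4-methoxybenzyl)oxy]-4a,5-dimethyl-4,4a,5,6-tetrahydronaphthalen-2(3H)-one | COc1ccc(CO[C@H]2C=CC3=CC(=O)[C@H](O[Si](C)(C)C(C)(C)C)C[C@]3(C)[C@H]2C)cc1
F10 | step 15 | (2E)-4-(diethoxyphosphoryl)but-2-enoic acid | CCOP(=O)(C/C=C/C(=O)O)OCC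
F11 | step 15 | (1R,2S,7R,8aR)-7-[(tert-butyldimethylsilyl)oxy]-1,8a-dimethyl-6-oxo-1,2,6,7,8,8a-hexahydronaphthalen-2-yl (2E)-4-(diethoxyphosphoryl)but-2-enoate | CCOP(=O)(C/C=C/C(=O)O[C@H]1C=CC2=CC(=O)[C@H](O[Si](C)(C)C(C)(C)C)C[C@]2(C)[C@H]1C)OCC
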